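Early in Thursday's run, at 20 °C, target reached 19% in 80.0 s, a rate of about 0.142 min⁻¹ as a fraction of the charge, as read. Sunday's and Tuesday's runs, at −21 °C, stayed within the scatter of 2 percentage points. The runs read target and nothing else, so I built the flask up on paper, one process at a time.

| setting | Sunday's | Thursday's | Tuesday's | gamma | zeta | eta | beta |
|---|---|---|---|---|---|---|---|
| starting material | 0.34 mM | 0.75 mM | 0.50 mM | 0.50 mM | 0.50 mM | 0.50 mM | 0.50 mM |
| protic impurity | 0.15 mM | 0.15 mM | 0.30 mM | 0.150 mM | 0.150 mM | 0.150 mM | 0.150 mM |
| temperature | −21 °C | 20 °C | −21 °C | −15 °C | 35 °C | −40 °C | 10 °C |
| remark | run made earlier | run made earlier | run made earlier |  |  |  |  |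
| time |  |  |  | 10 min | 10 min | 10 min | 10 min |

| Sunday's: time / min | Sunday's: target / % | Thursday's: time / s | Thursday's: target / % | Tuesday's: time / min | Tuesday's: target / % |
|---|---|---|---|---|---|
| 0.667 | 0 | 20.0 | 6 | 0.667 | 1 |
| 1.33 | 0 | 40.0 | 7 | 1.33 | 1 |
| 3.00 | 1 | 60.0 | 15 | 3.00 | 0 |
| 8.00 | 0 | 80.0 | 19 | 8.00 | 0 |

(readings scatter by 2 percentage points)

- what may be going on: starting material -> intermediate; intermediate <-> target; intermediate <-> isomer of the product; starting material + protic impurity -> quenched substrate

* the best flask by amount of target, in percent of the starting material charged; "all alike" if 1.5 percentage points covers them all (gamma / zeta / eta / beta / all alike)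
* amount of target at the end, in percent of the starting material charged, gamma
* amount of target at the end, in percent of the starting material charged, zeta
* amount of target at the end, in percent of the starting material charged, eta
* amount of target at the end, in percent of the starting material charged, beta

I began with the main step, starting material to intermediate to target. In a scheme of that step by itself, the ceiling for target is the whole charge. Then I added the quench. Starting material and protic impurity react one to one, and gamma, zeta, eta and beta share one charge: 0.50 mM and 0.150 mM. I divided the impurity charge by the starting material charge and took that from one, which gave 70.0%. This is the room, the share of the charge left for intermediate, target and isomer once the impurity is used up. It is a ratio of charges, so no time stands in it. The last addition was the isomer. It draws on the same intermediate, so target holds a share of the room. Both steps from intermediate run back, so that share can move with time, and no run read the isomer. So I committed to the room and to no yield.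

The forecast gave 1% for gamma, 45% for zeta, 0% for eta and 22% for beta, and it named zeta as best. On the isomer it said this “could lower zeta substantially, but it should still lead”.

The simulation gave 0.857% for gamma, 2.51% for zeta, 0% for eta and 35.4% for beta, so beta was best.

    starting material → intermediate (k = 0.110 s⁻¹, Ea = 68.0 kJ mol⁻¹)
    intermediate ⇌ target (K = 1.30, k = 0.0310 s⁻¹, Ea = 75.0 kJ mol⁻¹, ΔH = −15.0 kJ mol⁻¹)
    intermediate ⇌ isomer of the product (K = 290, k = 0.0130 s⁻¹, Ea = 92.0 kJ mol⁻¹, ΔH = −67.0 kJ mol⁻¹)
    starting material + protic impurity → quenched substrate (k = 400 M⁻¹ s⁻¹, Ea = 42.0 kJ mol⁻¹)
    (constants at 35 °C)

Beta had not come to rest at 10.0 min. Its starting material stood at 0.0804%, and intermediate, target and isomer together held 71.2%, against my room of 70.0%. Target was half of that pool. Zeta at the same time held 77.4%, more than the room, with 25% of its impurity unused, but target was 2.51% and isomer 73.3%. That is kinetic control giving way to thermodynamic control. Beta was heading the same way. At 100 min its three still summed to 71.3%, the isomer had risen to 45.7%, and target was down to a quarter of the pool, 18.4%.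

The runs stem from a simulated flask with constants of no real substance.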